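**Retrosynthetic overview**

1. The target is a flavone (rings A, C, B) with a prenyl group on C3 and a 3-methyl-2-oxobutyl chain on C6. The three phenols are freed last from MOM ethers; the C3–prenyl bond comes from a Stille coupling of a 3-iodoflavone; the side-chain ketone comes from OsO4/NaIO4 cleavage of a 1,1-disubstituted alkene.
2. Feature on which the plan rests: on ring A, C6 is the only hydrogen-bearing carbon ortho to the peri oxygen O5 (the other ortho carbon is the ring-fusion carbon C4a), and the benzylic CH2 and the carbonyl carbon of the C6 chain are the terminus and the central carbon of an allyl unit. The C6–CH2 bond is therefore made by aromatic Claisen rearrangement of the O5 (2-isopropylallyl) ether of the intact flavone.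
3. Ring order: rings A and B are bought (2',6'-dihydroxy-4'-methoxyacetophenone and 2,4-dihydroxybenzaldehyde). Ring C is closed by Claisen–Schmidt condensation, oxa-Michael cyclization and DDQ dehydrogenation, so that the MOM ethers and the acid-sensitive 2-alkylallyl ether never meet acid.
4. The allyl unit, 2-(bromomethyl)-3-methylbut-1-ene, comes from isovaleraldehyde (α-methylenation, Luche reduction, PBr3) and is put on one of the two equivalent hydroxyls of the acetophenone.
5. After the rearrangement: 5-OH is capped as a MOM ether, C3 is iodinated by deprotonation while the side chain is still an alkene (no enolizable ketone), the alkene is then cleaved while it is the only oxidizable alkene, and the prenyl group enters last.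

Key step: step 9

Remark: flavone numbering is used (O1, C2, C3, C4, C4a, C5–C8, C8a; ring B primed). The target has no stereocenter; flavanone 10, dienone 12 and diol 17 are racemic and their stereocenters are erased in the next operation.

**Route**

Step 1
Reactants: 1 isovaleraldehyde (3-methylbutanal)
Product: 2 3-methyl-2-methylidenebutanal
Conditions: aq. HCHO (37%), pyrrolidine (10 mol %), EtCO2H (10 mol %), i-PrOH, 45 °C
Reagents that add atoms: formaldehyde, C=O
Why: Amine-catalyzed Mannich condensation of the enolizable aldehyde with formaldehyde followed by elimination of the amine (α-methylenation) is a standard way to 2-alkylacroleins.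

Step 2
Reactants: 2 3-methyl-2-methylidenebutanal
Product: 3 3-methyl-2-methylidenebutan-1-ol
Conditions: NaBH4, CeCl3·7H2O, MeOH, 0 °C
Reagents that add atoms: none
Why: Luche reduction delivers hydride 1,2 to the enal and leaves the 1,1-disubstituted alkene untouched.

Step 3
Reactants: 3 3-methyl-2-methylidenebutan-1-ol
Product: 4 2-(bromomethyl)-3-methylbut-1-ene
Conditions: PBr3, Et2O, 0 °C
Reagents that add atoms: phosphorus tribromide, BrP(Br)Br
Why: Bromination of a primary allylic alcohol with PBr3 is reliable here because direct and allylically transposed substitution give the same bromide (both allyl termini are CH2).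

Step 4
Reactants: 5 2',6'-dihydroxy-4'-methoxyacetophenone; 4 2-(bromomethyl)-3-methylbut-1-ene
Product: 6 1-{2-hydroxy-4-methoxy-6-[(3-methyl-2-methylidenebutyl)oxy]phenyl}ethanone
Conditions: K2CO3 (1.1 equiv), 4 (1.05 equiv), acetone, reflux
Reagents that add atoms: none
Why: Williamson etherification of the symmetric diol should stop at the mono-ether, because the two hydroxyls are equivalent and the remaining one is deactivated by its hydrogen bond to the acetyl carbonyl.

Step 5
Reactants: 7 2,4-dihydroxybenzaldehyde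
Product: 8 2,4-bis(methoxymethoxy)benzaldehyde
Conditions: MOMCl (3 equiv), K2CO3, acetone, reflux
Reagents that add atoms: chloromethyl methyl ether (MOMCl), COCCl
Why: Williamson-type acetal protection of both phenols gives base-stable MOM ethers that can be removed at the end without hydrogenation or Lewis acids.

Step 6
Reactants: 6 1-{2-hydroxy-4-methoxy-6-[(3-methyl-2-methylidenebutyl)oxy]phenyl}ethanone; 8 2,4-bis(methoxymethoxy)benzaldehyde
Product: 9 (E)-3-[2,4-bis(methoxymethoxy)phenyl]-1-{2-hydroxy-4-methoxy-6-[(3-methyl-2-methylidenebutyl)oxy]phenyl}prop-2-en-1-one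
Conditions: KOH, EtOH–H2O, rt
Reagents that add atoms: none
Why: Claisen–Schmidt condensation (aldol addition, then E1cB dehydration to the E-enone) is standard for 2'-hydroxy-4',6'-dialkoxyacetophenones, and the MOM and allyl ethers are inert to aqueous base.

Step 7
Reactants: 9 the 2'-hydroxychalcone
Product: 10 racemic 2-[2,4-bis(methoxymethoxy)phenyl]-7-methoxy-5-[(3-methyl-2-methylidenebutyl)oxy]-2,3-dihydro-4H-chromen-4-one
Conditions: NaOAc, EtOH, reflux
Reagents that add atoms: none
Why: Base-mediated intramolecular oxa-Michael addition of the 2'-phenoxide closes ring C, the 6'-alkoxy group twisting the chalcone and favoring the flavanone; C2 forms as a racemate and becomes sp2 in step 8.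

Step 8
Reactants: 10 the flavanone
Product: 11 2-[2,4-bis(methoxymethoxy)phenyl]-7-methoxy-5-[(3-methyl-2-methylidenebutyl)oxy]-4H-chromen-4-one
Conditions: DDQ (2.5 equiv), 1,4-dioxane, reflux
Reagents that add atoms: none
Why: DDQ dehydrogenation of a fully O-protected flavanone to the flavone proceeds under neutral conditions that should spare the MOM ethers and the isolated 1,1-disubstituted alkene.

Step 9
Reactants: 11 2-[2,4-bis(methoxymethoxy)phenyl]-7-methoxy-5-[(3-methyl-2-methylidenebutyl)oxy]-4H-chromen-4-one
Product: 13 2-[2,4-bis(methoxymethoxy)phenyl]-5-hydroxy-7-methoxy-6-(3-methyl-2-methylidenebutyl)-4H-chromen-4-one, via cyclohexadienone tautomer 12 (not isolated)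
Conditions: PhNEt2, 200 °C, sealed tube, Ar
Reagents that add atoms: none
Why: Heating ether 11 should set off a concerted, suprafacial [3,3]-sigmatropic shift through a chair-like six-membered transition state (aromatic Claisen rearrangement; the closest precedent is the thermal rearrangement of 5-allyloxyflavones to 6-allyl-5-hydroxyflavones), in which the O5–CH2 bond breaks while the =CH2 terminus bonds to C6 to give dienone 12, whose tautomerization restores ring A as the 5-OH chelated to the C4 carbonyl. No ring is closed and no stereocenter remains, since C6 of 12 is sp3 only transiently. The selectivity needed is migration to C6 alone: the other carbon ortho to O5 is the ring-fusion carbon C4a, which carries no hydrogen and cannot rearomatize, whereas the C6 adduct bears a hydrogen and enolizes before a Cope shift could carry the chain on to C8. Both allyl termini are unsubstituted CH2 groups, so the shift can only deliver Ar–CH2–C(=CH2)–CH(CH3)2 and no reverse-allyl isomer can arise. C3 carries only hydrogen and the ring B phenols are MOM ethers, so 11 holds a single allyl aryl ether and no free phenol, and the basic solvent should suppress acid-catalyzed closure of the freed 5-OH onto the new alkene. Relief of the peri crowding between the O5 substituent and the C4 carbonyl, together with the new O5–H···O=C4 hydrogen bond, should favor the product.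

Step 10
Reactants: 13 the 5-hydroxy-6-allylated flavone
Product: 14 2-[2,4-bis(methoxymethoxy)phenyl]-7-methoxy-5-(methoxymethoxy)-6-(3-methyl-2-methylidenebutyl)-4H-chromen-4-one
Conditions: NaH, MOMCl, DMF, 0 °C to rt
Reagents that add atoms: chloromethyl methyl ether (MOMCl), COCCl
Why: Williamson-type protection with full deprotonation by NaH overcomes the chelation of the peri 5-OH and removes the only acidic proton before the strong-base step.

Step 11
Reactants: 14 the tris-MOM flavone
Product: 16 2-[2,4-bis(methoxymethoxy)phenyl]-3-iodo-7-methoxy-5-(methoxymethoxy)-6-(3-methyl-2-methylidenebutyl)-4H-chromen-4-one, via 3-lithioflavone 15 (not isolated)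
Conditions: LiN(i-Pr)2 (LDA, commercial solution, 1.3 equiv), THF, −78 °C; then I2, THF, −78 °C to rt
Reagents that add atoms: iodine, II
Why: Carbonyl-directed deprotonation of the vinylic C3–H of a flavone by LDA and iodine quench of the 3-lithio species is known chemistry; it is used here because electrophilic iodination would attack C8 and ring B, and it is run before the ketone exists.

Step 12
Reactants: 16 the 3-iodoflavone
Product: 18 2-[2,4-bis(methoxymethoxy)phenyl]-3-iodo-7-methoxy-5-(methoxymethoxy)-6-(3-methyl-2-oxobutyl)-4H-chromen-4-one, via vicinal diol 17 (not isolated)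
Conditions: OsO4 (cat.), NMO, acetone–H2O, rt; then NaIO4, rt
Reagents that add atoms: osmium tetroxide, O=[Os](=O)(=O)=O (catalytic oxygen carrier); N-methylmorpholine N-oxide, C[N+]1([O-])CCOCC1; water, O
Why: Upjohn dihydroxylation followed by periodate glycol cleavage converts the only electron-rich alkene into the ketone, the tetrasubstituted iodo-enone C2=C3 bond of the pyranone being inert to OsO4.

Step 13
Reactants: 18 the 3-iodo ketone; 19 tributyl(3-methylbut-2-en-1-yl)stannane
Product: 20 2-[2,4-bis(methoxymethoxy)phenyl]-7-methoxy-5-(methoxymethoxy)-3-(3-methylbut-2-en-1-yl)-6-(3-methyl-2-oxobutyl)-4H-chromen-4-one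
Conditions: Pd(PPh3)4 (5 mol %), DMF, 90 °C
Reagents that add atoms: none
Why: Stille coupling (oxidative addition of zerovalent palladium into the activated C3–I bond, transmetalation, reductive elimination at the less hindered allyl terminus) should give the linear prenyl group under neutral conditions that tolerate the enolizable ketone.

Step 14
Reactants: 20 the tris-MOM prenylflavone
Product: 21 2-(2,4-dihydroxyphenyl)-5-hydroxy-7-methoxy-3-(3-methylbut-2-en-1-yl)-6-(3-methyl-2-oxobutyl)-4H-chromen-4-one (target)
Conditions: HCl (3 M in MeOH), 45 °C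
Reagents that add atoms: none
Why: Acid-catalyzed acetal exchange with methanol removes the three MOM groups, and the mild acid and temperature are chosen so that the prenyl alkene is not hydrated and the chelated 5-OH does not condense with the side-chain ketone.

**Compound list**

1 | isovaleraldehyde (3-methylbutanal) | CC(C)CC=O | starting material
2 | 3-methyl-2-methylidenebutanal | CC(C)C(=C)C=O | intermediate
3 | 3-methyl-2-methylidenebutan-1-ol | CC(C)C(=C)CO | intermediate
4 | 2-(bromomethyl)-3-methylbut-1-ene | CC(C)C(=C)CBr | intermediate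
5 | 2',6'-dihydroxy-4'-methoxyacetophenone | COc1cc(O)c(C(C)=O)c(O)c1 | starting material
6 | 1-{2-hydroxy-4-methoxy-6-[(3-methyl-2-methylidenebutyl)oxy]phenyl}ethanone | COc1cc(O)c(C(C)=O)c(OCC(=C)C(C)C)c1 | intermediate
7 | 2,4-dihydroxybenzaldehyde | O=Cc1ccc(O)cc1O | starting material
8 | 2,4-bis(methoxymethoxy)benzaldehyde | COCOc1ccc(C=O)c(OCOC)c1 | intermediate
9 | (E)-3-[2,4-bis(methoxymethoxy)phenyl]-1-{2-hydroxy-4-methoxy-6-[(3-methyl-2-methylidenebutyl)oxy]phenyl}prop-2-en-1-one | COc1cc(O)c(C(=O)/C=C/c2ccc(OCOC)cc2OCOC)c(OCC(=C)C(C)C)c1 | intermediate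
10 | racemic 2-[2,4-bis(methoxymethoxy)phenyl]-7-methoxy-5-[(3-methyl-2-methylidenebutyl)oxy]-2,3-dihydro-4H-chromen-4-one | COc1cc2c(c(OCC(=C)C(C)C)c1)C(=O)CC(c1ccc(OCOC)cc1OCOC)O2 | intermediate
11 | 2-[2,4-bis(methoxymethoxy)phenyl]-7-methoxy-5-[(3-methyl-2-methylidenebutyl)oxy]-4H-chromen-4-one | COc1cc2oc(-c3ccc(OCOC)cc3OCOC)cc(=O)c2c(OCC(=C)C(C)C)c1 | intermediate
12 | racemic 2-[2,4-bis(methoxymethoxy)phenyl]-7-methoxy-6-(3-methyl-2-methylidenebutyl)-4H-chromene-4,5(6H)-dione (cyclohexadienone tautomer of 13) | COC1=CC2=C(C(=O)C1CC(=C)C(C)C)C(=O)C=C(c1ccc(OCOC)cc1OCOC)O2 | intermediate (not isolated)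
13 | 2-[2,4-bis(methoxymethoxy)phenyl]-5-hydroxy-7-methoxy-6-(3-methyl-2-methylidenebutyl)-4H-chromen-4-one | COc1cc2oc(-c3ccc(OCOC)cc3OCOC)cc(=O)c2c(O)c1CC(=C)C(C)C | intermediate
14 | 2-[2,4-bis(methoxymethoxy)phenyl]-7-methoxy-5-(methoxymethoxy)-6-(3-methyl-2-methylidenebutyl)-4H-chromen-4-one | COc1cc2oc(-c3ccc(OCOC)cc3OCOC)cc(=O)c2c(OCOC)c1CC(=C)C(C)C | intermediate
15 | 3-lithio derivative of 14 | COc1cc2oc(-c3ccc(OCOC)cc3OCOC)c([Li])c(=O)c2c(OCOC)c1CC(=C)C(C)C | intermediate (not isolated)
16 | 2-[2,4-bis(methoxymethoxy)phenyl]-3-iodo-7-methoxy-5-(methoxymethoxy)-6-(3-methyl-2-methylidenebutyl)-4H-chromen-4-one | COc1cc2oc(-c3ccc(OCOC)cc3OCOC)c(I)c(=O)c2c(OCOC)c1CC(=C)C(C)C | intermediate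
17 | racemic 2-[2,4-bis(methoxymethoxy)phenyl]-6-[2-hydroxy-2-(hydroxymethyl)-3-methylbutyl]-3-iodo-7-methoxy-5-(methoxymethoxy)-4H-chromen-4-one | COc1cc2oc(-c3ccc(OCOC)cc3OCOC)c(I)c(=O)c2c(OCOC)c1CC(O)(CO)C(C)C | intermediate (not isolated)
18 | 2-[2,4-bis(methoxymethoxy)phenyl]-3-iodo-7-methoxy-5-(methoxymethoxy)-6-(3-methyl-2-oxobutyl)-4H-chromen-4-one | COc1cc2oc(-c3ccc(OCOC)cc3OCOC)c(I)c(=O)c2c(OCOC)c1CC(=O)C(C)C | intermediate
19 | tributyl(3-methylbut-2-en-1-yl)stannane | CCCC[Sn](CCCC)(CCCC)CC=C(C)C | starting material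
20 | 2-[2,4-bis(methoxymethoxy)phenyl]-7-methoxy-5-(methoxymethoxy)-3-(3-methylbut-2-en-1-yl)-6-(3-methyl-2-oxobutyl)-4H-chromen-4-one | COc1cc2oc(-c3ccc(OCOC)cc3OCOC)c(CC=C(C)C)c(=O)c2c(OCOC)c1CC(=O)C(C)C | intermediate
21 | 2-(2,4-dihydroxyphenyl)-5-hydroxy-7-methoxy-3-(3-methylbut-2-en-1-yl)-6-(3-methyl-2-oxobutyl)-4H-chromen-4-one | COc1cc2oc(-c3ccc(O)cc3O)c(CC=C(C)C)c(=O)c2c(O)c1CC(=O)C(C)C | target

**Step count**

Total steps: 14. Longest linear sequence: 13 steps (1 → 21 through steps 1–4 and 6–14); step 5 is a one-step side branch.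

**Steps most likely to fail**

Step 9 (Claisen rearrangement). At 200 °C the allyl ether may fragment at the O5–CH2 bond instead of rearranging, or the freed 5-OH may add across the new 1,1-disubstituted alkene to give a dihydrofuran. Fallback: the C6–CH2 bond would be made by cross-coupling; it sets out from 11 (and from bromide 4) and returns at 13.
- The allyl group of 11 is removed with Pd(PPh3)4 and morpholine in THF to give 2-[2,4-bis(methoxymethoxy)phenyl]-5-hydroxy-7-methoxy-4H-chromen-4-one F1.
- Iodination with benzyltrimethylammonium dichloroiodate and CaCO3 in CH2Cl2–MeOH, which is directed by the free chelated 5-OH to its ortho carbon C6, should give 2-[2,4-bis(methoxymethoxy)phenyl]-5-hydroxy-6-iodo-7-methoxy-4H-chromen-4-one F2.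
- Bromide 4 and Bu3SnLi in THF give tributyl(3-methyl-2-methylidenebutyl)stannane F3.
- Stille coupling of F2 with F3 (Pd(PPh3)4, DMF, 90 °C) should give 13; both allyl termini of F3 lead to the same product.

Step 11 (C3 lithiation and iodination). Deprotonation may occur at the wrong site (the benzylic and allylic C6–CH2, C8–H, or the ring B C3'–H between the two MOM ethers), or the amide may add to the pyranone. Fallback: C3 would be functionalized by oxidation instead of deprotonation; it sets out from 14 and returns at 20.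
- The alkene of 14 is cleaved first (OsO4 cat., NMO, then NaIO4) to give 2-[2,4-bis(methoxymethoxy)phenyl]-7-methoxy-5-(methoxymethoxy)-6-(3-methyl-2-oxobutyl)-4H-chromen-4-one F4.
- Dimethyldioxirane in acetone–CH2Cl2 should epoxidize the C2=C3 bond to the racemic 2,3-epoxide 2-[2,4-bis(methoxymethoxy)phenyl]-2,3-epoxy-7-methoxy-5-(methoxymethoxy)-6-(3-methyl-2-oxobutyl)chroman-4-one F5.
- On silica gel F5 should isomerize to the flavonol 2-[2,4-bis(methoxymethoxy)phenyl]-3-hydroxy-7-methoxy-5-(methoxymethoxy)-6-(3-methyl-2-oxobutyl)-4H-chromen-4-one F6.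
- PhNTf2 and K2CO3 in THF convert F6 into the triflate 2-[2,4-bis(methoxymethoxy)phenyl]-7-methoxy-5-(methoxymethoxy)-6-(3-methyl-2-oxobutyl)-4-oxo-4H-chromen-3-yl trifluoromethanesulfonate F7.
- Stille coupling of F7 with 19 (Pd(PPh3)4, LiCl, dioxane, 90 °C) should give 20.

Step 13 (Stille prenylation). The allyl–palladium intermediate may couple through its substituted terminus and give the 1,1-dimethylallyl isomer, or the iodide may be lost by protodeiodination. Fallback: the prenyl group would be built in two stages; it sets out from 18 and returns at 20.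
- Stille coupling of 18 with allyltributylstannane (Pd(PPh3)4, DMF, 90 °C), where the two allyl termini are equivalent, gives 3-allyl-2-[2,4-bis(methoxymethoxy)phenyl]-7-methoxy-5-(methoxymethoxy)-6-(3-methyl-2-oxobutyl)-4H-chromen-4-one F8.
- Cross-metathesis of F8 with 2-methylbut-2-ene and the second-generation Grubbs catalyst in CH2Cl2 at 40 °C should give 20.

**Further compounds**

F1 | step 9 | 2-[2,4-bis(methoxymethoxy)phenyl]-5-hydroxy-7-methoxy-4H-chromen-4-one | COc1cc2oc(-c3ccc(OCOC)cc3OCOC)cc(=O)c2c(O)c1
F2 | step 9 | 2-[2,4-bis(methoxymethoxy)phenyl]-5-hydroxy-6-iodo-7-methoxy-4H-chromen-4-one | COc1cc2oc(-c3ccc(OCOC)cc3OCOC)cc(=O)c2c(O)c1I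
F3 | step 9 | tributyl(3-methyl-2-methylidenebutyl)stannane | CCCC[Sn](CCCC)(CCCC)CC(=C)C(C)C
F4 | step 11 | 2-[2,4-bis(methoxymethoxy)phenyl]-7-methoxy-5-(methoxymethoxy)-6-(3-methyl-2-oxobutyl)-4H-chromen-4-one | COc1cc2oc(-c3ccc(OCOC)cc3OCOC)cc(=O)c2c(OCOC)c1CC(=O)C(C)C
F5 | step 11 | racemic 2-[2,4-bis(methoxymethoxy)phenyl]-2,3-epoxy-7-methoxy-5-(methoxymethoxy)-6-(3-methyl-2-oxobutyl)chroman-4-one | COc1cc2c(c(OCOC)c1CC(=O)C(C)C)C(=O)C1OC1(c1ccc(OCOC)cc1OCOC)O2
F6 | step 11 | 2-[2,4-bis(methoxymethoxy)phenyl]-3-hydroxy-7-methoxy-5-(methoxymethoxy)-6-(3-methyl-2-oxobutyl)-4H-chromen-4-one | COc1cc2oc(-c3ccc(OCOC)cc3OCOC)c(O)c(=O)c2c(OCOC)c1CC(=O)C(C)C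
F7 | step 11 | 2-[2,4-bis(methoxymethoxy)phenyl]-7-methoxy-5-(methoxymethoxy)-6-(3-methyl-2-oxobutyl)-4-oxo-4H-chromen-3-yl trifluoromethanesulfonate | COc1cc2oc(-c3ccc(OCOC)cc3OCOC)c(OS(=O)(=O)C(F)(F)F)c(=O)c2c(OCOC)c1CC(=O)C(C)C
F8 | step 13 | 3-allyl-2-[2,4-bis(methoxymethoxy)phenyl]-7-methoxy-5-(methoxymethoxy)-6-(3-methyl-2-oxobutyl)-4H-chromen-4-one | COc1cc2oc(-c3ccc(OCOC)cc3OCOC)c(CC=C)c(=O)c2c(OCOC)c1CC(=O)C(C)C
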